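**Plan**

- Numbering (carotenoid): keto-end ring C1–C6, chain C7–C15/C15'–C7', acyloxymethyl carbon C19, cyclohex-2-ene ring C1'–C6'. Cuts: C8–C9 (acyl–alkenyl, made last), C11=C12 and C11'=C12' (Wittig), C9'=C10' (Horner–Wadsworth–Emmons), and the laurate C–O bond.
- Enabling feature: in the keto-end ring the C3 carbinol is homoallylic to the tetrasubstituted C5=C6 bond, and C6 is the γ-carbon of the C8 carbonyl. This is the retron of a bicyclo[3.1.0]hexane with a C3–C5 bond, C4 as cyclopropane CH2 and an exocyclic C6=C7–C8(=O)OEt.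
- Ring, forward: 2-methylcyclopentenone → CBS reduction → directed cyclopropanation → ketone → gem-dimethylation → ethoxyacetylide/Meyer–Schuster → acid hydration cleaves the shared bond, so the cyclopentane grows by one carbon into the 3-hydroxycyclohexene bearing CH2–C(=O).
- Chain, forward: (R)-α-ionone → C15 phosphonium salt → C25 aldehyde (with the C10 dialdehyde) → C25 phosphonium salt → Wittig with a laurate-bearing C4 stannyl enal (from butynediol) → C29 alkenylstannane, acylated last with the ring thioester.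
- Stereochemistry: C3 from a CBS reduction, relayed by hydroxyl-directed Simmons–Smith reaction and inversion in the ring expansion; C6' from (R)-α-ionone; C3' from a second CBS reduction; C9=C10 from syn-hydrostannation; the other alkenes from olefinations with thermal equilibration to E.

Key step: step 7

Assumption: (R)-α-ionone of high enantiomeric purity (natural grade) is taken as purchasable; racemic material would have to be resolved first.

**Step 1**
Reactants: 1 2-methylcyclopent-2-en-1-one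
Product: 2 (1R)-2-methylcyclopent-2-en-1-ol
Conditions: (S)-2-methyl-CBS-oxazaborolidine (10 mol %), BH3·SMe2, THF, −20 °C; MeOH quench
Reagents that add atoms: none
Why: Corey–Bakshi–Shibata reduction: the carbonyl binds with the 2-methylalkenyl arm as the large group and is reduced 1,2, which with the (S)-catalyst should set the (R)-carbinol.

**Step 2**
Reactants: 2 (1R)-2-methylcyclopent-2-en-1-ol
Product: 3 (1S,2R,5R)-1-methylbicyclo[3.1.0]hexan-2-ol
Conditions: Et2Zn, CH2I2, CH2Cl2, 0 °C → rt
Reagents that add atoms: diiodomethane, ICI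
Why: Hydroxyl-directed Simmons–Smith cyclopropanation: the zinc alkoxide delivers the methylene to the alkene face syn to oxygen, so both ring-fusion centres follow from the carbinol of 2.

**Step 3**
Reactants: 3 (1S,2R,5R)-1-methylbicyclo[3.1.0]hexan-2-ol
Product: 4 (1S,5R)-1-methylbicyclo[3.1.0]hexan-2-one
Conditions: Dess–Martin periodinane, NaHCO3, CH2Cl2, rt
Reagents that add atoms: none
Why: Dess–Martin oxidation of a secondary alcohol under buffered conditions; the cyclopropane centres cannot epimerise because C1 is quaternary.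

**Step 4**
Reactants: 4 (1S,5R)-1-methylbicyclo[3.1.0]hexan-2-one
Product: 6 (1S,5S)-1,3,3-trimethylbicyclo[3.1.0]hexan-2-one, via 3-monomethyl ketone 5 (not isolated)
Conditions: KN(SiMe3)2 (1.2 equiv), THF, −78 °C, then MeI, −78 → 0 °C; second identical cycle in the same flask
Reagents that add atoms: iodomethane, CI
Why: Enolate alkylation: C3 is the only enolisable position of 4, so two deprotonation/methylation cycles should install the geminal dimethyl group without touching the stereocentres.

**Step 5**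
Reactants: 6 (1S,5S)-1,3,3-trimethylbicyclo[3.1.0]hexan-2-one; 7 ethoxyacetylene
Product: 9 (1S,5S)-2-(ethoxyethynyl)-1,3,3-trimethylbicyclo[3.1.0]hexan-2-ol (C2 epimers), via lithium ethoxyacetylide 8 (not isolated)
Conditions: 7, n-BuLi, THF, −78 °C; then 6, −78 → 0 °C; aq. NH4Cl
Reagents that add atoms: none
Why: 1,2-Addition of a small lithium acetylide to a hindered ketone that cannot enolise; the new carbinol centre is unimportant because it is removed in step 6.

**Step 6**
Reactants: 9 (1S,5S)-2-(ethoxyethynyl)-1,3,3-trimethylbicyclo[3.1.0]hexan-2-ol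
Product: 10 ethyl 2-[(1S,5S)-1,3,3-trimethylbicyclo[3.1.0]hexan-2-ylidene]acetate (mixture of alkene isomers)
Conditions: Sc(OTf)3 (5 mol %), EtOH (5 equiv), CH2Cl2, rt
Reagents that add atoms: none
Why: Meyer–Schuster rearrangement of an ethoxyalkynyl carbinol (1,3-shift of oxygen through a dialkoxy-stabilised cation) gives the conjugated ester from a ketone too hindered for phosphonate olefination; under these mild conditions the cyclopropane should stay closed, and the alkene geometry is of no consequence.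

**Step 7**
Reactants: 10 ethyl 2-[(1S,5S)-1,3,3-trimethylbicyclo[3.1.0]hexan-2-ylidene]acetate
Product: 11 ethyl 2-[(4R)-4-hydroxy-2,6,6-trimethylcyclohex-1-en-1-yl]acetate
Conditions: TfOH (20 mol %), H2O (10 equiv), (CF3)2CHOH, 0 °C → rt; aq. NaHCO3
Reagents that add atoms: water, O
Why: Proposed new method: protonation of the enoate carbonyl gives a hydroxy(ethoxy)allyl cation whose γ-terminus (ring C2 of 10) is a tertiary cyclopropylcarbinyl centre; water attacks the cyclopropane methine C5 from the side opposite the shared C1–C5 bond while that bond breaks, and the resulting dienol is protonated at the α-carbon to leave the β,γ-unsaturated ester with the tetrasubstituted ring alkene. The closest known reaction types are the acid-catalysed cyclopropylcarbinyl-to-homoallyl ring expansions of bicyclo[3.1.0]hexan-2-yl cations (thujane to p-menthane type, retro-i-steroid rearrangement) and the acid-mediated homoconjugate addition to cyclopropyl ketones; the vinylogous use on a cyclopropane-fused alkylidene acetate is the new element. No ring is closed: the cyclohexene arises by scission of the zero-atom bridge of the fused cyclopentane–cyclopropane, a one-carbon expansion of the five-membered ring. The only new stereocentre, the carbinol carbon, is set by inversion at the cyclopropane methine fixed in step 2, because the bridged cation is opened anti to the breaking bond. The step needs cleavage of the internal and not the external cyclopropane bond: internal cleavage places positive charge on a secondary and not a primary carbon and gives the less strained six-membered homoallylic alcohol, and under reversible, strongly ionising conditions the tertiary hydration product and any primary alcohol from external opening can re-enter the same cation, so the cyclohexenol should accumulate as the thermodynamic sink. The ester conjugation keeps the charge from wandering, suppresses elimination and Wagner–Meerwein scrambling, and fixes the position of the alkene.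

**Step 8**
Reactants: 11 ethyl 2-[(4R)-4-hydroxy-2,6,6-trimethylcyclohex-1-en-1-yl]acetate
Product: 12 S-phenyl 2-[(4R)-4-hydroxy-2,6,6-trimethylcyclohex-1-en-1-yl]ethanethioate
Conditions: Me3Al (3 equiv), PhSH (3 equiv), CH2Cl2, 0 °C → rt
Reagents that add atoms: thiophenol, Sc1ccccc1
Why: Aluminium thiolate-mediated conversion of an ester into a thioester (transacylation by Me2AlSPh); the medium is not basic, so the β,γ-double bond should stay in the ring, and the free hydroxyl is carried as its aluminium alkoxide.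

**Step 9**
Reactants: 13 but-2-yne-1,4-diol
Product: 14 4-[(tert-butyldimethylsilyl)oxy]but-2-yn-1-ol
Conditions: NaH (1.0 equiv), THF, rt; then t-BuMe2SiCl (1.0 equiv)
Reagents that add atoms: tert-butyldimethylsilyl chloride, CC(C)(C)[Si](C)(C)Cl
Why: Monosilylation of a symmetric diol via its sparingly soluble monosodium alkoxide, which is silylated faster than it is deprotonated a second time.

**Step 10**
Reactants: 14 4-[(tert-butyldimethylsilyl)oxy]but-2-yn-1-ol
Product: 15 (2E)-4-[(tert-butyldimethylsilyl)oxy]-2-(tributylstannyl)but-2-en-1-ol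
Conditions: Bu3SnH (1.1 equiv), PdCl2(PPh3)2 (2 mol %), THF, 0 °C → rt
Reagents that add atoms: tributyltin hydride, CCCC[SnH](CCCC)CCCC
Why: Palladium-catalysed hydrostannation: H and Sn add syn, and tin should go to the alkyne carbon next to the free hydroxymethyl group and away from the bulky silyl ether, which fixes the two CH2O groups cis as needed for C9=C10.

**Step 11**
Reactants: 15 (2E)-4-[(tert-butyldimethylsilyl)oxy]-2-(tributylstannyl)but-2-en-1-ol
Product: 16 (2E)-4-[(tert-butyldimethylsilyl)oxy]-2-(tributylstannyl)but-2-en-1-yl dodecanoate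
Conditions: dodecanoyl chloride, pyridine, DMAP (cat.), CH2Cl2, 0 °C
Reagents that add atoms: dodecanoyl chloride, CCCCCCCCCCCC(=O)Cl
Why: Acylation of the primary allylic alcohol with the acid chloride under nucleophilic catalysis.

**Step 12**
Reactants: 16 (2E)-4-[(tert-butyldimethylsilyl)oxy]-2-(tributylstannyl)but-2-en-1-yl dodecanoate
Product: 17 (2E)-4-hydroxy-2-(tributylstannyl)but-2-en-1-yl dodecanoate
Conditions: Bu4NF, AcOH (1:1), THF, 0 °C
Reagents that add atoms: none
Why: Fluoride desilylation buffered with acetic acid, so that neither acyl migration to the neighbouring cis hydroxymethyl group nor protodestannylation should occur.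

**Step 13**
Reactants: 17 (2E)-4-hydroxy-2-(tributylstannyl)but-2-en-1-yl dodecanoate
Product: 18 (2E)-4-oxo-2-(tributylstannyl)but-2-en-1-yl dodecanoate
Conditions: MnO2 (activated, excess), CH2Cl2, rt
Reagents that add atoms: none
Why: MnO2 oxidation of a primary allylic alcohol under neutral conditions, which should keep the alkene geometry, the C–Sn bond and the ester.

**Step 14**
Reactants: 19 (R)-α-ionone, (3E)-4-[(1R)-2,6,6-trimethylcyclohex-2-en-1-yl]but-3-en-2-one
Product: 20 ethyl (2E,4E)-3-methyl-5-[(1R)-2,6,6-trimethylcyclohex-2-en-1-yl]penta-2,4-dienoate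
Conditions: triethyl phosphonoacetate, NaH (slight deficit relative to the phosphonate), THF, 0 → 50 °C; chromatography
Reagents that add atoms: triethyl phosphonoacetate, CCOC(=O)CP(=O)(OCC)OCC
Why: Horner–Wadsworth–Emmons olefination of the methyl ketone favours the (2E) ester; the weakly basic phosphonate anion should not deprotonate the doubly allylic ring C–H, and the minor (2Z) isomer is removed by chromatography.

**Step 15**
Reactants: 20 ethyl (2E,4E)-3-methyl-5-[(1R)-2,6,6-trimethylcyclohex-2-en-1-yl]penta-2,4-dienoate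
Product: 21 ethyl (2E,4E)-3-methyl-5-[(1R)-2,6,6-trimethyl-4-oxocyclohex-2-en-1-yl]penta-2,4-dienoate
Conditions: Rh2(cap)4 (dirhodium tetrakis(caprolactamate), 1 mol %), t-BuOOH (70% in H2O, 5 equiv), CH2Cl2, rt
Reagents that add atoms: tert-butyl hydroperoxide, CC(C)(C)OO
Why: Dirhodium-catalysed allylic C–H oxidation with tert-butyl hydroperoxide (radical chain via tert-butylperoxyl): the ring CH2 next to the trisubstituted alkene is the only secondary allylic position, the tertiary allylic ring C–H being shielded by the geminal methyl groups.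

**Step 16**
Reactants: 21 ethyl (2E,4E)-3-methyl-5-[(1R)-2,6,6-trimethyl-4-oxocyclohex-2-en-1-yl]penta-2,4-dienoate
Product: 22 ethyl (2E,4E)-5-[(1R,4R)-4-hydroxy-2,6,6-trimethylcyclohex-2-en-1-yl]-3-methylpenta-2,4-dienoate
Conditions: (S)-2-methyl-CBS-oxazaborolidine (20 mol %), BH3·SMe2, THF, −20 °C; MeOH quench
Reagents that add atoms: none
Why: Corey–Bakshi–Shibata reduction under reagent control: with the alkenyl arm as the large group the (S)-catalyst should give the (4R)-allylic alcohol, trans to the side chain, irrespective of the remote ring stereocentre.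

**Step 17**
Reactants: 22 ethyl (2E,4E)-5-[(1R,4R)-4-hydroxy-2,6,6-trimethylcyclohex-2-en-1-yl]-3-methylpenta-2,4-dienoate
Product: 23 (2E,4E)-5-[(1R,4R)-4-hydroxy-2,6,6-trimethylcyclohex-2-en-1-yl]-3-methylpenta-2,4-dien-1-ol
Conditions: i-Bu2AlH (3.5 equiv), CH2Cl2, −78 °C; Rochelle salt work-up
Reagents that add atoms: none
Why: 1,2-Reduction of the conjugated ester to the primary allylic alcohol by the aluminium hydride at low temperature.

**Step 18**
Reactants: 23 (2E,4E)-5-[(1R,4R)-4-hydroxy-2,6,6-trimethylcyclohex-2-en-1-yl]-3-methylpenta-2,4-dien-1-ol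
Product: 24 [(2E,4E)-5-[(1R,4R)-4-hydroxy-2,6,6-trimethylcyclohex-2-en-1-yl]-3-methylpenta-2,4-dien-1-yl]triphenylphosphonium bromide
Conditions: PPh3·HBr, MeOH, 0 °C → rt
Reagents that add atoms: triphenylphosphine hydrobromide, Br.P(c1ccccc1)(c1ccccc1)c1ccccc1
Why: Acid-mediated SN1-type substitution: the primary dienylic alcohol ionises to a pentadienyl cation far more readily than the ring allylic alcohol at 0 °C, and triphenylphosphine captures it at the terminal carbon to keep the diene conjugated.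

**Step 19**
Reactants: 24 the C15 phosphonium bromide; 25 (2E,4E,6E)-2,7-dimethylocta-2,4,6-trienedial
Product: 27 (2E,4E,6E,8E,10E,12E)-13-[(1R,4R)-4-hydroxy-2,6,6-trimethylcyclohex-2-en-1-yl]-2,7,11-trimethyltrideca-2,4,6,8,10,12-hexaenal, via C15 ylide 26 (not isolated)
Conditions: NaOMe, MeOH/CH2Cl2, 0 °C → rt, 25 in excess (2 equiv); then heptane, reflux, dark
Reagents that add atoms: none
Why: Wittig olefination of a dialdehyde used in excess to secure mono-condensation; the new disubstituted double bond forms as an E/Z mixture whose hindered Z isomer is equilibrated thermally to E.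

**Step 20**
Reactants: 27 the C25 hydroxy aldehyde
Product: 28 (2E,4E,6E,8E,10E,12E)-13-[(1R,4R)-4-hydroxy-2,6,6-trimethylcyclohex-2-en-1-yl]-2,7,11-trimethyltrideca-2,4,6,8,10,12-hexaen-1-ol
Conditions: NaBH4, EtOH/THF, 0 °C
Reagents that add atoms: none
Why: Chemoselective 1,2-reduction of the polyene aldehyde by borohydride.

**Step 21**
Reactants: 28 the C25 diol
Product: 29 [(2E,4E,6E,8E,10E,12E)-13-[(1R,4R)-4-hydroxy-2,6,6-trimethylcyclohex-2-en-1-yl]-2,7,11-trimethyltrideca-2,4,6,8,10,12-hexaen-1-yl]triphenylphosphonium bromide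
Conditions: PPh3·HBr, MeOH/CH2Cl2, 0 °C, short reaction time, dark
Reagents that add atoms: triphenylphosphine hydrobromide, Br.P(c1ccccc1)(c1ccccc1)c1ccccc1
Why: Same SN1-type phosphonium salt formation as in step 18; the cation from the primary polyenylic alcohol forms under milder conditions than the ring allyl cation, so brief exposure at low temperature should spare the ring hydroxyl.

**Step 22**
Reactants: 29 the C25 phosphonium bromide; 18 (2E)-4-oxo-2-(tributylstannyl)but-2-en-1-yl dodecanoate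
Product: 31 (2E,4E,6E,8E,10E,12E,14E,16E)-17-[(1R,4R)-4-hydroxy-2,6,6-trimethylcyclohex-2-en-1-yl]-6,11,15-trimethyl-2-(tributylstannyl)heptadeca-2,4,6,8,10,12,14,16-octaen-1-yl dodecanoate, via C25 ylide 30 (not isolated)
Conditions: NaN(SiMe3)2 (1.0 equiv), THF, −78 °C; then 18, −78 °C → rt; then heptane, 80 °C, dark
Reagents that add atoms: none
Why: Wittig olefination with a preformed polyenyl ylide, so no free base is left to touch the laurate; the hindered Z isomer at the new C11=C12 bond is equilibrated thermally to E, iodine being avoided because of the C–Sn bond.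

**Step 23**
Reactants: 31 the C29 alkenylstannane; 12 S-phenyl 2-[(4R)-4-hydroxy-2,6,6-trimethylcyclohex-1-en-1-yl]ethanethioate
Product: 32 (2E,4E,6E,8E,10E,12E,14E,16E)-2-{2-[(4R)-4-hydroxy-2,6,6-trimethylcyclohex-1-en-1-yl]acetyl}-17-[(1R,4R)-4-hydroxy-2,6,6-trimethylcyclohex-2-en-1-yl]-6,11,15-trimethylheptadeca-2,4,6,8,10,12,14,16-octaen-1-yl dodecanoate (target)
Conditions: Pd2(dba)3 (5 mol %), P(2-furyl)3 (20 mol %), CuO2PPh2 (1.5 equiv), THF, rt → 40 °C, argon, dark
Reagents that add atoms: none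
Why: Liebeskind–Srogl ketone synthesis: oxidative addition of zerovalent palladium to the thioester C–S bond (thiolate scavenged by copper), tin-to-palladium transmetalation with retention at C9 and reductive elimination form the C8–C9 bond under neutral conditions that tolerate both free hydroxyls, the laurate and the base-sensitive β,γ-unsaturated ketone.

**Compound list**

1 | 2-methylcyclopent-2-en-1-one | CC1=CCCC1=O | starting material
2 | (1R)-2-methylcyclopent-2-en-1-ol | O[C@H]1C(C)=CCC1 | intermediate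
3 | (1S,2R,5R)-1-methylbicyclo[3.1.0]hexan-2-ol | O[C@@H]1CC[C@@H]2C[C@]12C | intermediate
4 | (1S,5R)-1-methylbicyclo[3.1.0]hexan-2-one | O=C1CC[C@@H]2C[C@]12C | intermediate
5 | (1S,5R)-1,3-dimethylbicyclo[3.1.0]hexan-2-one (C3 epimers) | O=C1C(C)C[C@@H]2C[C@]12C | intermediate (not isolated)
6 | (1S,5S)-1,3,3-trimethylbicyclo[3.1.0]hexan-2-one | O=C1C(C)(C)C[C@@H]2C[C@]12C | intermediate
7 | ethoxyacetylene | CCOC#C | starting material
8 | lithium ethoxyacetylide | [Li]C#COCC | intermediate (not isolated)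
9 | (1S,5S)-2-(ethoxyethynyl)-1,3,3-trimethylbicyclo[3.1.0]hexan-2-ol (C2 epimers) | CCOC#CC1(O)C(C)(C)C[C@@H]2C[C@]12C | intermediate
10 | ethyl 2-[(1S,5S)-1,3,3-trimethylbicyclo[3.1.0]hexan-2-ylidene]acetate (alkene isomers) | CCOC(=O)C=C1C(C)(C)C[C@@H]2C[C@]12C | intermediate
11 | ethyl 2-[(4R)-4-hydroxy-2,6,6-trimethylcyclohex-1-en-1-yl]acetate | CCOC(=O)CC1=C(C)C[C@@H](O)CC1(C)C | intermediate
12 | S-phenyl 2-[(4R)-4-hydroxy-2,6,6-trimethylcyclohex-1-en-1-yl]ethanethioate | O=C(CC1=C(C)C[C@@H](O)CC1(C)C)Sc1ccccc1 | intermediate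
13 | but-2-yne-1,4-diol | OCC#CCO | starting material
14 | 4-[(tert-butyldimethylsilyl)oxy]but-2-yn-1-ol | CC(C)(C)[Si](C)(C)OCC#CCO | intermediate
15 | (2E)-4-[(tert-butyldimethylsilyl)oxy]-2-(tributylstannyl)but-2-en-1-ol | OC/C(=C\CO[Si](C)(C)C(C)(C)C)[Sn](CCCC)(CCCC)CCCC | intermediate
16 | (2E)-4-[(tert-butyldimethylsilyl)oxy]-2-(tributylstannyl)but-2-en-1-yl dodecanoate | CCCCCCCCCCCC(=O)OC/C(=C\CO[Si](C)(C)C(C)(C)C)[Sn](CCCC)(CCCC)CCCC | intermediate
17 | (2E)-4-hydroxy-2-(tributylstannyl)but-2-en-1-yl dodecanoate | CCCCCCCCCCCC(=O)OC/C(=C\CO)[Sn](CCCC)(CCCC)CCCC | intermediate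
18 | (2E)-4-oxo-2-(tributylstannyl)but-2-en-1-yl dodecanoate | CCCCCCCCCCCC(=O)OC/C(=C\C=O)[Sn](CCCC)(CCCC)CCCC | intermediate
19 | (R)-α-ionone, (3E)-4-[(1R)-2,6,6-trimethylcyclohex-2-en-1-yl]but-3-en-2-one | CC(=O)/C=C/[C@H]1C(C)=CCCC1(C)C | starting material
20 | ethyl (2E,4E)-3-methyl-5-[(1R)-2,6,6-trimethylcyclohex-2-en-1-yl]penta-2,4-dienoate | CCOC(=O)/C=C(C)/C=C/[C@H]1C(C)=CCCC1(C)C | intermediate
21 | ethyl (2E,4E)-3-methyl-5-[(1R)-2,6,6-trimethyl-4-oxocyclohex-2-en-1-yl]penta-2,4-dienoate | CCOC(=O)/C=C(C)/C=C/[C@H]1C(C)=CC(=O)CC1(C)C | intermediate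
22 | ethyl (2E,4E)-5-[(1R,4R)-4-hydroxy-2,6,6-trimethylcyclohex-2-en-1-yl]-3-methylpenta-2,4-dienoate | CCOC(=O)/C=C(C)/C=C/[C@H]1C(C)=C[C@H](O)CC1(C)C | intermediate
23 | (2E,4E)-5-[(1R,4R)-4-hydroxy-2,6,6-trimethylcyclohex-2-en-1-yl]-3-methylpenta-2,4-dien-1-ol | OC/C=C(C)/C=C/[C@H]1C(C)=C[C@H](O)CC1(C)C | intermediate
24 | [(2E,4E)-5-[(1R,4R)-4-hydroxy-2,6,6-trimethylcyclohex-2-en-1-yl]-3-methylpenta-2,4-dien-1-yl]triphenylphosphonium bromide | [Br-].C(/C=C(C)/C=C/[C@H]1C(C)=C[C@H](O)CC1(C)C)[P+](c1ccccc1)(c1ccccc1)c1ccccc1 | intermediate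
25 | (2E,4E,6E)-2,7-dimethylocta-2,4,6-trienedial | O=C/C(C)=C/C=C/C=C(C)/C=O | starting material
26 | ylide of 24, (2E,4E)-5-[(1R,4R)-4-hydroxy-2,6,6-trimethylcyclohex-2-en-1-yl]-3-methylpenta-2,4-dienylidene(triphenyl)phosphorane | C(/C=C(C)/C=C/[C@H]1C(C)=C[C@H](O)CC1(C)C)=P(c1ccccc1)(c1ccccc1)c1ccccc1 | intermediate (not isolated)
27 | (2E,4E,6E,8E,10E,12E)-13-[(1R,4R)-4-hydroxy-2,6,6-trimethylcyclohex-2-en-1-yl]-2,7,11-trimethyltrideca-2,4,6,8,10,12-hexaenal | O=C/C(C)=C/C=C/C=C(C)/C=C/C=C(C)/C=C/[C@H]1C(C)=C[C@H](O)CC1(C)C | intermediate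
28 | (2E,4E,6E,8E,10E,12E)-13-[(1R,4R)-4-hydroxy-2,6,6-trimethylcyclohex-2-en-1-yl]-2,7,11-trimethyltrideca-2,4,6,8,10,12-hexaen-1-ol | OC/C(C)=C/C=C/C=C(C)/C=C/C=C(C)/C=C/[C@H]1C(C)=C[C@H](O)CC1(C)C | intermediate
29 | [(2E,4E,6E,8E,10E,12E)-13-[(1R,4R)-4-hydroxy-2,6,6-trimethylcyclohex-2-en-1-yl]-2,7,11-trimethyltrideca-2,4,6,8,10,12-hexaen-1-yl]triphenylphosphonium bromide | [Br-].C(/C(C)=C/C=C/C=C(C)/C=C/C=C(C)/C=C/[C@H]1C(C)=C[C@H](O)CC1(C)C)[P+](c1ccccc1)(c1ccccc1)c1ccccc1 | intermediate
30 | ylide of 29, the corresponding trideca-2,4,6,8,10,12-hexaenylidene(triphenyl)phosphorane | C(/C(C)=C/C=C/C=C(C)/C=C/C=C(C)/C=C/[C@H]1C(C)=C[C@H](O)CC1(C)C)=P(c1ccccc1)(c1ccccc1)c1ccccc1 | intermediate (not isolated)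
31 | (2E,4E,6E,8E,10E,12E,14E,16E)-17-[(1R,4R)-4-hydroxy-2,6,6-trimethylcyclohex-2-en-1-yl]-6,11,15-trimethyl-2-(tributylstannyl)heptadeca-2,4,6,8,10,12,14,16-octaen-1-yl dodecanoate | CCCCCCCCCCCC(=O)OC\C(=C/C=C/C(C)=C/C=C/C=C(C)/C=C/C=C(C)/C=C/[C@H]1C(C)=C[C@H](O)CC1(C)C)[Sn](CCCC)(CCCC)CCCC | intermediate
32 | (2E,4E,6E,8E,10E,12E,14E,16E)-2-{2-[(4R)-4-hydroxy-2,6,6-trimethylcyclohex-1-en-1-yl]acetyl}-17-[(1R,4R)-4-hydroxy-2,6,6-trimethylcyclohex-2-en-1-yl]-6,11,15-trimethylheptadeca-2,4,6,8,10,12,14,16-octaen-1-yl dodecanoate | CCCCCCCCCCCC(=O)OC\C(=C/C=C/C(C)=C/C=C/C=C(C)/C=C/C=C(C)/C=C/[C@H]1C(C)=C[C@H](O)CC1(C)C)C(=O)CC1=C(C)C[C@@H](O)CC1(C)C | target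

**Step count and risks**

Total: 23 steps. Longest linear sequence: 10 steps (19 → 32, steps 14–23).

Steps most likely to fail:

1. Step 7 (proposed new method). What may go wrong: water may open the external cyclopropane bond at the primary carbon, which gives a cyclopentene and no ring expansion. Stereochemical integrity may be partly lost if an open secondary cation intervenes. The ester may hydrolyse or lactonise onto the ring alkene under the acid. Fallback (known chemistry, gives up the ring expansion): it sets out from 7, used as its lithium salt 8, and returns to the route at 11. Two equivalents of 8 are added (THF, −78 °C) to purchased (4R,6R)-4-hydroxy-2,2,6-trimethylcyclohexan-1-one F1 to give (4R,6R)-1-(ethoxyethynyl)-2,2,6-trimethylcyclohexane-1,4-diol F2. Meyer–Schuster rearrangement (Sc(OTf)3, EtOH, CH2Cl2) then gives ethyl 2-[(4R,6R)-4-hydroxy-2,2,6-trimethylcyclohexylidene]acetate F3. Deconjugation of F3 by dianion formation (LiN(i-Pr)2, HMPA, THF, −78 °C) and kinetic α-protonation moves the double bond into the ring and gives 11; the carbinol centre comes from F1.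

2. Step 23. What may go wrong: slow transmetalation of the α-branched alkenylstannane, protodestannylation, ionisation of the allylic laurate by zerovalent palladium, and isomerisation or decomposition of the polyene on prolonged exposure to the metals. Fallback: it sets out from 16 and 12 and returns at 32, forming the C8–C9 bond on small fragments and joining the polyene last. Iododestannylation of 16 (I2, CH2Cl2, 0 °C) gives (2E)-4-[(tert-butyldimethylsilyl)oxy]-2-iodobut-2-en-1-yl dodecanoate F4. Fukuyama reduction of 12 (Et3SiH, Pd/C, acetone) gives 2-[(4R)-4-hydroxy-2,6,6-trimethylcyclohex-1-en-1-yl]acetaldehyde F5. Nozaki–Hiyama–Kishi coupling of F4 with F5 (CrCl2, NiCl2 cat., DMF) gives the allylic alcohol (2E)-4-[(tert-butyldimethylsilyl)oxy]-2-{1-hydroxy-2-[(4R)-4-hydroxy-2,6,6-trimethylcyclohex-1-en-1-yl]ethyl}but-2-en-1-yl dodecanoate F6. MnO2 oxidises only its allylic hydroxyl to the enone F7. Bu4NF/AcOH frees the primary alcohol F8, and MnO2 gives the oxo-enal F9. Wittig reaction of F9 with ylide 30 (from 29, NaN(SiMe3)2, THF, −78 °C) followed by thermal equilibration gives 32.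

3. Step 21. What may go wrong: acid ionisation of the ring allylic hydroxyl (dehydration or methanolysis) and allylic scrambling of the polyenyl cation during salt formation. Fallback: it sets out from 28 and returns at 31 without any acid. Chemoselective chlorination of the primary allylic alcohol (MsCl, LiCl, 2,4,6-collidine, DMF, 0 °C) gives (1R,4R)-4-[(1E,3E,5E,7E,9E,11E)-13-chloro-3,7,12-trimethyltrideca-1,3,5,7,9,11-hexaen-1-yl]-3,5,5-trimethylcyclohex-2-en-1-ol F10. Michaelis–Becker reaction (NaP(O)(OEt)2, THF, 0 °C) gives the diethyl phosphonate F11. Horner–Wadsworth–Emmons reaction of F11 with 18 (NaN(SiMe3)2, 2 equiv, THF, −78 °C) gives 31 with the E geometry favoured.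

**Further compounds**

F1 | step 7 | (4R,6R)-4-hydroxy-2,2,6-trimethylcyclohexan-1-one | O=C1[C@H](C)C[C@@H](O)CC1(C)C
F2 | step 7 | (4R,6R)-1-(ethoxyethynyl)-2,2,6-trimethylcyclohexane-1,4-diol (C1 epimers) | CCOC#CC1(O)[C@H](C)C[C@@H](O)CC1(C)C
F3 | step 7 | ethyl 2-[(4R,6R)-4-hydroxy-2,2,6-trimethylcyclohexylidene]acetate | CCOC(=O)C=C1[C@H](C)C[C@@H](O)CC1(C)C
F4 | step 23 | (2E)-4-[(tert-butyldimethylsilyl)oxy]-2-iodobut-2-en-1-yl dodecanoate | CCCCCCCCCCCC(=O)OC/C(I)=C\CO[Si](C)(C)C(C)(C)C
F5 | step 23 | 2-[(4R)-4-hydroxy-2,6,6-trimethylcyclohex-1-en-1-yl]acetaldehyde | O=CCC1=C(C)C[C@@H](O)CC1(C)C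
F6 | step 23 | (2E)-4-[(tert-butyldimethylsilyl)oxy]-2-{1-hydroxy-2-[(4R)-4-hydroxy-2,6,6-trimethylcyclohex-1-en-1-yl]ethyl}but-2-en-1-yl dodecanoate | CCCCCCCCCCCC(=O)OC/C(=C\CO[Si](C)(C)C(C)(C)C)C(O)CC1=C(C)C[C@@H](O)CC1(C)C
F7 | step 23 | (2E)-4-[(tert-butyldimethylsilyl)oxy]-2-{2-[(4R)-4-hydroxy-2,6,6-trimethylcyclohex-1-en-1-yl]acetyl}but-2-en-1-yl dodecanoate | CCCCCCCCCCCC(=O)OC/C(=C\CO[Si](C)(C)C(C)(C)C)C(=O)CC1=C(C)C[C@@H](O)CC1(C)C
F8 | step 23 | (2E)-4-hydroxy-2-{2-[(4R)-4-hydroxy-2,6,6-trimethylcyclohex-1-en-1-yl]acetyl}but-2-en-1-yl dodecanoate | CCCCCCCCCCCC(=O)OC/C(=C\CO)C(=O)CC1=C(C)C[C@@H](O)CC1(C)C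
F9 | step 23 | (2E)-2-{2-[(4R)-4-hydroxy-2,6,6-trimethylcyclohex-1-en-1-yl]acetyl}-4-oxobut-2-en-1-yl dodecanoate | CCCCCCCCCCCC(=O)OC/C(=C\C=O)C(=O)CC1=C(C)C[C@@H](O)CC1(C)C
F10 | step 21 | (1R,4R)-4-[(1E,3E,5E,7E,9E,11E)-13-chloro-3,7,12-trimethyltrideca-1,3,5,7,9,11-hexaen-1-yl]-3,5,5-trimethylcyclohex-2-en-1-ol | ClC/C(C)=C/C=C/C=C(C)/C=C/C=C(C)/C=C/[C@H]1C(C)=C[C@H](O)CC1(C)C
F11 | step 21 | diethyl [(2E,4E,6E,8E,10E,12E)-13-[(1R,4R)-4-hydroxy-2,6,6-trimethylcyclohex-2-en-1-yl]-2,7,11-trimethyltrideca-2,4,6,8,10,12-hexaen-1-yl]phosphonate | CCOP(=O)(OCC)C/C(C)=C/C=C/C=C(C)/C=C/C=C(C)/C=C/[C@H]1C(C)=C[C@H](O)CC1(C)C
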